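## Structural features

The target is a single oxolane (tetrahydrofuran) ring. C2 and C5 each carry a 4-hydroxy-3,5-dimethoxyphenyl ring through an aryl–C bond, and C3 and C4 each carry a hydroxymethyl group. C2, C3, C4 and C5 are four contiguous stereocentres, and the descriptors place all four substituents on one face (2,3-cis, 3,4-cis, 4,5-cis). Because the two aryl groups are identical, a mirror plane runs through O1 and the midpoint of C3–C4: the compound is meso, (2R,3R,4S,5S), and only relative configuration has to be controlled. The all-cis arrangement is the most crowded diastereomer, so it has to be set kinetically and cannot be reached or repaired by equilibration. The fragile sites are the C2–O1 and C5–O1 bonds, which are benzylic ethers para to an oxygen donor (acid ionises them and epimerises C2/C5; hydrogenolysis catalysts can cleave them), and the 2,6-dimethoxyphenols, which oxidise easily as phenoxides. The real difficulty is therefore a contrathermodynamic relative configuration on an acid-labile ring, not the carbon count. The key step exploits the fact that C2–O1–C5 with its two identical aryl groups is a symmetrical carbonyl ylide (a C–O–C 1,3-dipole), while C3–C4 with its two cis one-carbon arms is a cyclic Z-alkene diacyl unit, so one (3+2) cycloaddition across C2–C3 and C4–C5 can deliver the ring and all four stereocentres.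

## Logic of the disconnections

8 from 7. No skeletal bond is cut. The four C–H bonds of the two CH2OH groups on C3 and C4 are exchanged for the two C=O groups and bridging oxygen of a cyclic anhydride, and the two phenolic O–H bonds for O–acyl bonds of a hindered ester. The anhydride ties C3 and C4 into a cis relation and reveals a Z-alkene dipolarophile. An aryl ester, unlike a benzyl ether, falls to the same hydride that reduces the anhydride, so no hydrogenolysis has to be run next to the benzylic C2–O1 and C5–O1 bonds, and the endgame shrinks to one step. The forward step must reduce four carbonyl groups without enolisation at C3/C4 and must be worked up without acid.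

7 from 4 and 5, through 6. The bonds C2–C3 and C4–C5 are cut, which opens the oxolane ring and separates the C2–O1–C5 unit from the C3–C4 unit. The cut follows the mirror plane of 7, so both fragments are symmetrical, and it removes the only ring of the skeleton and all four stereocentres in one retro-step. What remains is 5, which is achiral, and 4, whose two stereocentres are erased on opening. The forward step must generate 6 from 4 under conditions that 7 survives, 6 must adopt the W geometry, and 5 must approach in the endo sense.

4 from 3. The two C–O bonds of the oxirane are cut, which is removal of one oxygen atom from an alkene. This leaves 3, which is symmetrical and has no stereocentre. The forward step needs a neutral oxygen-transfer reagent, because the electron-rich diaryl oxirane rearranges under acid.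

3 from two molecules of 2. The central C=C bond is cut into two identical aldehyde carbons. This halves the carbon skeleton and uses the symmetry again. The forward step is a reductive carbonyl coupling that must leave the aryl ester intact; the alkene geometry is not critical.

2 from 1. The O–acyl bond is cut to reach 1, which is cheap and commercial. The forward step only has to acylate a hindered phenol.

## Other disconnections considered

Alternative 1: The cut is at the two aryl–C bonds (C2–aryl and C5–aryl), with the ring already present. In the forward sense the cis bis(quinolin-8-yl) diamide A1 would be arylated twice with aryl iodide A2 under Pd(OAc)2 and AgOAc to give the all-cis diamide A3.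
- Mechanism: each amide binds divalent palladium through its N,N-chelate, a cis-fused five-membered palladacycle forms at the neighbouring CH2, oxidative addition of A2 gives tetravalent palladium, and reductive elimination makes the C–aryl bond on the amide face.
- In its favour: the 2,3-cis and 4,5-cis relations are enforced by the geometry of the palladacycle. On that point it is better than the chosen plan, whose C2/C3 relation rests on an endo preference. It needs no photochemistry, and it uses the symmetry two-directionally, as the chosen plan does.
- Against it: the C–H bonds to be broken lie next to the ring oxygen, a position that directed palladation of saturated oxygen heterocycles is expected to reach less readily. Two chelating amides in one molecule can sequester the catalyst, and the second arylation has to occur on an already crowded face. The two auxiliaries of A3 must then be removed from a congested all-cis diamide without epimerising C3/C4 (activation, then reduction), and the benzyl ethers still have to be hydrogenolysed beside the benzylic ring C–O bonds.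
- Comparison: on step count it is about equal to the chosen plan at best and more likely longer, and it builds no ring in its key step.

Alternative 2: The cut is at C3–C4, O1–C2 and O1–C5 at the furan oxidation level. In the forward sense the ester-tethered diyne A4 would cyclise under [CpRu(MeCN)3]PF6 with dimethyl sulfoxide as oxygen donor to the furan-fused lactone A5.
- Mechanism: oxidative coupling of the two alkynes on ruthenium gives a ruthenacycle with carbene character at the aryl-bearing carbons, the sulfoxide transfers its oxygen to one of them, and closure gives the furan.
- In its favour: three bonds and two rings form in one step. In bond count per step this is better than the chosen plan, and the key step has no stereochemical risk because it creates no stereocentre. A4 comes from standard alkyne couplings and an esterification.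
- Against it: A5 is flat. All four stereocentres would have to be set afterwards by all-cis hydrogenation of a tetrasubstituted 2,5-diaryl furan. Delivery of hydrogen from one face would give the right relative configuration in principle, but such furans are reluctant substrates. Partly reduced intermediates can isomerise and change face, and each benzylic C–O bond created is exposed to hydrogenolysis under the forcing conditions required. The lactone must then be reduced.
- Comparison: the chosen plan sets ring and stereochemistry together, whereas this one defers the whole stereochemical problem to its least reliable step and needs more steps overall.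

Alternative 3: The cut is at the exocyclic C3–CH2 bond. In the forward sense the bromomethylsilyl ether A6, a 2-aryl cyclic enol ether that already holds C4 and C5 in a cis relation, would be treated with Bu3SnH to give the bridged all-cis product A7.
- Mechanism: the silylmethyl radical adds 6-exo to C3, forming a cis-fused oxasilinane, and the benzylic C2 radical then takes hydrogen on the convex face. Oxidative cleavage of the C–Si bond of A7 and debenzylation would lead to 8.
- In its favour: the C3/C4 cis relation is enforced by the short tether and the C2 configuration by the shape of the bicycle. For these two centres the control is more dependable than an endo preference, so on that point it is better than the chosen plan. The radical chain is tolerant of the ether functions.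
- Against it: the key step sets only two of the four stereocentres. The other two, and an acid-sensitive enol ether, must already be present in A6, which needs its own multi-step stereocontrolled synthesis. 6-exo closure competes with direct reduction of the radical, a stoichiometric tin reagent is used, and the mirror symmetry of 8 is not exploited at all.
- Comparison: it is clearly longer in step count, and the final hydrogenolysis issue remains.

Key step: step 4

Remark on the chemistry: 8 is meso, so no absolute stereocontrol is needed. 4 is chiral and is used as the racemate (one enantiomer is drawn in the list), which has no consequence because 6, 7 and 8 are achiral. The relative configurations of 4 (trans) and of 7 and 8 (all-cis) are mutually consistent. The phenols are carried as pivalates so that the final hydride step also unmasks them and no hydrogenolysis is needed.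

Step 1
Reactants: 1 4-hydroxy-3,5-dimethoxybenzaldehyde (syringaldehyde)
Product: 2 4-formyl-2,6-dimethoxyphenyl 2,2-dimethylpropanoate
Conditions: PivCl, Et3N, DMAP (cat.), CH2Cl2, 0 °C → rt
Reagents that add atoms: pivaloyl chloride, CC(C)(C)C(=O)Cl
Why: DMAP-catalysed O-acylation (nucleophilic acyl substitution) of the hindered but acidic phenol; the hindered aryl pivalate is chosen because esters of this kind are expected to tolerate low-valent titanium and to be cleaved later by the hydride that reduces the anhydride. No stereocentre is formed.

Step 2
Reactants: 2 4-formyl-2,6-dimethoxyphenyl 2,2-dimethylpropanoate (two molecules)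
Product: 3 (E)-1,2-bis[3,5-dimethoxy-4-(pivaloyloxy)phenyl]ethene
Conditions: TiCl4, Zn, THF, −10 °C → reflux; aq. K2CO3 work-up
Reagents that add atoms: none
Why: McMurry reductive coupling: low-valent titanium joins the two aldehyde carbons by pinacol-type C–C coupling and then deoxygenates to the alkene, and aromatic aldehydes should give mainly the E-stilbene. The geometry is not critical, because the opening in step 4 is expected to converge on one ylide geometry.

Step 3
Reactants: 3 (E)-1,2-bis[3,5-dimethoxy-4-(pivaloyloxy)phenyl]ethene
Product: 4 rac-trans-2,3-bis[3,5-dimethoxy-4-(pivaloyloxy)phenyl]oxirane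
Conditions: dimethyldioxirane (acetone solution), CH2Cl2, 0 °C → rt, dark
Reagents that add atoms: dimethyldioxirane, CC1(C)OO1
Why: Dioxirane epoxidation is a concerted electrophilic oxygen-atom transfer through a spiro transition state and is stereospecific, so the E-alkene should give the trans-oxirane as a racemate. The only by-product is acetone, so the acid-sensitive electron-rich oxirane never meets a carboxylic acid.

Step 4
Reactants: 4 rac-trans-2,3-bis[3,5-dimethoxy-4-(pivaloyloxy)phenyl]oxirane; 5 maleic anhydride
Product: 7 all-cis-2,5-bis[3,5-dimethoxy-4-(pivaloyloxy)phenyl]tetrahydrofuran-3,4-dicarboxylic anhydride (meso), via W-shaped carbonyl ylide 6 (not isolated)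
Conditions: 9,10-dicyanoanthracene (cat.), hν (420 nm), dry MeCN, rt, Ar
Reagents that add atoms: none
Why: Photoexcited 9,10-dicyanoanthracene accepts an electron from the electron-rich oxirane 4, the radical cation breaks its C–C bond, and back electron transfer returns the neutral carbonyl ylide 6; this electron-transfer opening replaces a thermal conrotatory opening, which would need forcing temperatures for an oxirane without acceptor groups on the ring carbons. The opened species is expected to relax to the exo,exo (W) geometry whichever oxirane isomer it comes from, so both aryl groups take the outer positions of the C2–O1–C5 dipole. 6 then adds to 5 in a concerted suprafacial–suprafacial [π4s+π2s] 1,3-dipolar cycloaddition, the closest known type being the addition of sensitiser-generated diaryl carbonyl ylides (and of W-shaped azomethine ylides) to electron-poor cyclic Z-alkenes, with the HOMO of the electron-rich dipole matched to the LUMO of the anhydride. The oxolane ring closes in this single (3+2) event by simultaneous formation of C2–C3 and C4–C5, and the anhydride ring is carried in unchanged as the cis-fused second ring. C2 and C5 become cis because of the W geometry of 6; C3 and C4 are cis because the Z geometry of 5 is transferred stereospecifically; the C2/C3 and C4/C5 relations are set by endo approach, in which the anhydride lies under the C–O–C unit and its carbonyl groups face the aryl-bearing termini. The step therefore needs endo over exo selectivity, which the compact cyclic dipolarophile, donor–acceptor attraction between the aryl-substituted termini and the anhydride carbonyls, and the absence of inward substituents on 6 should favour. Excitation of the sensitiser alone with visible light avoids direct excitation of 5 and photo-Fries chemistry of the aryl esters, dry acetonitrile keeps water from intercepting the radical cation or the anhydride, and a moderate excess of the dipolarophile should let trapping outrun reclosure of 6.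

Step 5
Reactants: 7 all-cis-2,5-bis[3,5-dimethoxy-4-(pivaloyloxy)phenyl]tetrahydrofuran-3,4-dicarboxylic anhydride
Product: 8 all-cis-[2,5-bis(4-hydroxy-3,5-dimethoxyphenyl)tetrahydrofuran-3,4-diyl]dimethanol, (2R,3R,4S,5S), meso
Conditions: LiAlH4 (excess), THF, 0 °C → rt; then EtOAc, aq. KNaC4H4O6
Reagents that add atoms: none
Why: LiAlH4 reduces both anhydride carbonyls to primary alkoxides (hydride reduction of a cyclic anhydride to the 1,4-diol) and cleaves both aryl pivalates to phenoxides in the same operation, so no hydrogenolysis is run near the benzylic C2–O1 and C5–O1 bonds. No stereocentre is formed; C3 and C4 should keep their configuration because hydride addition to the carbonyl carbons is faster than enolisation, and the buffered tartrate work-up avoids acid-induced ionisation at C2/C5.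

## Compound list

1 | 4-hydroxy-3,5-dimethoxybenzaldehyde (syringaldehyde) | COc1cc(C=O)cc(OC)c1O | starting material
2 | 4-formyl-2,6-dimethoxyphenyl 2,2-dimethylpropanoate | COc1cc(C=O)cc(OC)c1OC(=O)C(C)(C)C | intermediate
3 | (E)-1,2-bis[3,5-dimethoxy-4-(pivaloyloxy)phenyl]ethene | COc1cc(/C=C/c2cc(OC)c(OC(=O)C(C)(C)C)c(OC)c2)cc(OC)c1OC(=O)C(C)(C)C | intermediate
4 | rac-trans-2,3-bis[3,5-dimethoxy-4-(pivaloyloxy)phenyl]oxirane ((2S,3S) enantiomer drawn, racemate used) | COc1cc([C@@H]2O[C@H]2c2cc(OC)c(OC(=O)C(C)(C)C)c(OC)c2)cc(OC)c1OC(=O)C(C)(C)C | intermediate
5 | maleic anhydride | O=C1OC(=O)C=C1 | starting material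
6 | W-shaped (exo,exo) carbonyl ylide with a 3,5-dimethoxy-4-(pivaloyloxy)phenyl group on each carbon terminus, formed in the flask and not isolated | COc1cc(/C=[O+]/[CH-]c2cc(OC)c(OC(=O)C(C)(C)C)c(OC)c2)cc(OC)c1OC(=O)C(C)(C)C | intermediate
7 | all-cis-2,5-bis[3,5-dimethoxy-4-(pivaloyloxy)phenyl]tetrahydrofuran-3,4-dicarboxylic anhydride (meso) | COc1cc([C@H]2O[C@@H](c3cc(OC)c(OC(=O)C(C)(C)C)c(OC)c3)[C@@H](C(=O)O5)[C@H]2C5=O)cc(OC)c1OC(=O)C(C)(C)C | intermediate
8 | all-cis-[2,5-bis(4-hydroxy-3,5-dimethoxyphenyl)tetrahydrofuran-3,4-diyl]dimethanol, (2R,3R,4S,5S), meso | COc1cc([C@H]2O[C@@H](c3cc(OC)c(O)c(OC)c3)[C@@H](CO)[C@H]2CO)cc(OC)c1O | target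

## Step count and least certain steps

Total step count: 5. Longest linear sequence: 5 steps (1 → 2 → 3 → 4 → 7 → 8).

**Step 4 (key step).**
- What may go wrong: exo approach of 5 may compete with endo approach, which would place the anhydride trans to the aryl groups. Electron transfer from the reduced sensitiser to 5 may open stepwise radical-ion coupling that erodes the stereospecific transfer of alkene geometry. The opened radical cation may rearrange by 1,2-shift to a carbonyl isomer. The anhydride may be opened by moisture during isolation.
- Fallback: it sets out from 4 and takes the C2/C3 relation out of the cycloaddition. The same sensitised opening is run with dimethyl but-2-ynedioate as the trap, which should give dimethyl cis-2,5-bis[3,5-dimethoxy-4-(pivaloyloxy)phenyl]-2,5-dihydrofuran-3,4-dicarboxylate F1. Here only the 2,5-cis relation comes from the ylide. Hydrogenation (H2, Rh/Al2O3, EtOAc) should deliver both hydrogens to the face opposite the two aryl groups and so push both ester groups onto the aryl face, giving all-cis dimethyl 2,5-bis[3,5-dimethoxy-4-(pivaloyloxy)phenyl]tetrahydrofuran-3,4-dicarboxylate F2. LiAlH4 in THF then reduces both esters and removes both pivalates, and the route is rejoined at 8.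

**Step 5.**
- What may go wrong: reduction may stall at the lactone oxidation level. Base-mediated epimerisation at C3/C4 may occur at the transient aldehyde level, driven by relief of the all-cis strain. The phenoxides may trigger opening of the benzylic ring ether or be oxidised by air. Traces of acid in work-up or chromatography may epimerise C2/C5.
- Fallback: it sets out from 7 and separates the two events under non-basic conditions. Hydrolysis (H2O, THF, rt) should give all-cis 2,5-bis[3,5-dimethoxy-4-(pivaloyloxy)phenyl]tetrahydrofuran-3,4-dicarboxylic acid F3. BH3·THF, an electrophilic reductant that prefers carboxylic acids over aryl esters, should give all-cis {2,5-bis[3,5-dimethoxy-4-(pivaloyloxy)phenyl]tetrahydrofuran-3,4-diyl}dimethanol F4, which no longer has an epimerisable centre next to a carbonyl group. i-Bu2AlH in CH2Cl2 at −78 °C then removes the pivalates, and the route is rejoined at 8.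

**Step 3.**
- What may go wrong: acid- or Lewis-acid-induced 1,2-shift (Meinwald-type rearrangement) of the electron-rich diaryl oxirane may occur during reaction, concentration or chromatography, and excess oxidant may attack the trioxygenated rings.
- Fallback: it sets out from 2 and builds the oxirane under basic conditions by sulfur-ylide epoxidation instead of alkene oxidation. NaBH4 in MeOH should give 4-(hydroxymethyl)-2,6-dimethoxyphenyl 2,2-dimethylpropanoate F5. Tetrahydrothiophene with HBF4·OEt2 converts it into 1-[3,5-dimethoxy-4-(pivaloyloxy)benzyl]tetrahydrothiophenium tetrafluoroborate F6. Deprotonation with LiN(SiMe3)2 in THF at −78 °C in the presence of a second equivalent of 2 should give mainly the trans-oxirane by reversible betaine formation (Corey–Chaykovsky-type epoxidation). The route is rejoined at 4, and step 2 is bypassed as well.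

**Step 2.**
- What may go wrong: the coupling may stop at the pinacol stage, the titanium and zinc Lewis acids may cleave the aryl esters at reflux, and over-reduction of the alkene may occur.
- Fallback: it sets out from 2 and makes the alkene by metathesis instead of reductive coupling. Wittig methylenation (MePPh3Br, KOt-Bu, THF, 0 °C) should give 4-ethenyl-2,6-dimethoxyphenyl 2,2-dimethylpropanoate F7. Homometathesis with the second-generation Grubbs catalyst RuCl2(=CHPh)(H2IMes)(PCy3) in CH2Cl2 at 40 °C, with loss of ethene, should give the E-stilbene, and the route is rejoined at 3.

## Further compounds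

F1 | step 4 | dimethyl cis-2,5-bis[3,5-dimethoxy-4-(pivaloyloxy)phenyl]-2,5-dihydrofuran-3,4-dicarboxylate | COC(=O)C1=C(C(=O)OC)[C@@H](c2cc(OC)c(OC(=O)C(C)(C)C)c(OC)c2)O[C@H]1c1cc(OC)c(OC(=O)C(C)(C)C)c(OC)c1
F2 | step 4 | all-cis dimethyl 2,5-bis[3,5-dimethoxy-4-(pivaloyloxy)phenyl]tetrahydrofuran-3,4-dicarboxylate | COc1cc([C@H]2O[C@@H](c3cc(OC)c(OC(=O)C(C)(C)C)c(OC)c3)[C@@H](C(=O)OC)[C@H]2C(=O)OC)cc(OC)c1OC(=O)C(C)(C)C
F3 | step 5 | all-cis 2,5-bis[3,5-dimethoxy-4-(pivaloyloxy)phenyl]tetrahydrofuran-3,4-dicarboxylic acid | COc1cc([C@H]2O[C@@H](c3cc(OC)c(OC(=O)C(C)(C)C)c(OC)c3)[C@@H](C(O)=O)[C@H]2C(O)=O)cc(OC)c1OC(=O)C(C)(C)C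
F4 | step 5 | all-cis {2,5-bis[3,5-dimethoxy-4-(pivaloyloxy)phenyl]tetrahydrofuran-3,4-diyl}dimethanol | COc1cc([C@H]2O[C@@H](c3cc(OC)c(OC(=O)C(C)(C)C)c(OC)c3)[C@@H](CO)[C@H]2CO)cc(OC)c1OC(=O)C(C)(C)C
F5 | step 3 | 4-(hydroxymethyl)-2,6-dimethoxyphenyl 2,2-dimethylpropanoate | COc1cc(CO)cc(OC)c1OC(=O)C(C)(C)C
F6 | step 3 | 1-[3,5-dimethoxy-4-(pivaloyloxy)benzyl]tetrahydrothiophenium tetrafluoroborate | COc1cc(C[S+]2CCCC2)cc(OC)c1OC(=O)C(C)(C)C.F[B-](F)(F)F
F7 | step 2 | 4-ethenyl-2,6-dimethoxyphenyl 2,2-dimethylpropanoate | COc1cc(C=C)cc(OC)c1OC(=O)C(C)(C)C
A1 | alternative 1 | cis-N,N'-di(quinolin-8-yl)tetrahydrofuran-3,4-dicarboxamide (meso) | O=C(Nc1cccc2cccnc12)[C@@H]1COC[C@@H]1C(=O)Nc1cccc2cccnc12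
A2 | alternative 1 | 2-(benzyloxy)-5-iodo-1,3-dimethoxybenzene | COc1cc(I)cc(OC)c1OCc1ccccc1
A3 | alternative 1 | all-cis-2,5-bis(4-benzyloxy-3,5-dimethoxyphenyl)-N,N'-di(quinolin-8-yl)tetrahydrofuran-3,4-dicarboxamide | COc1cc([C@H]2O[C@@H](c3cc(OC)c(OCc4ccccc4)c(OC)c3)[C@@H](C(=O)Nc3cccc4cccnc34)[C@H]2C(=O)Nc2cccc3cccnc23)cc(OC)c1OCc1ccccc1
A4 | alternative 2 | 3-(4-benzyloxy-3,5-dimethoxyphenyl)prop-2-yn-1-yl 3-(4-benzyloxy-3,5-dimethoxyphenyl)prop-2-ynoate | COc1cc(C#CCOC(=O)C#Cc2cc(OC)c(OCc3ccccc3)c(OC)c2)cc(OC)c1OCc1ccccc1
A5 | alternative 2 | 4,6-bis(4-benzyloxy-3,5-dimethoxyphenyl)-1H,3H-furo[3,4-c]furan-1-one | O=C1OCc2c(-c3cc(OC)c(OCc4ccccc4)c(OC)c3)oc(-c3cc(OC)c(OCc4ccccc4)c(OC)c3)c12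
A6 | alternative 3 | (bromomethyl)dimethylsilyl ether of the 4,5-cis 2,5-bis(4-benzyloxy-3,5-dimethoxyphenyl)-4,5-dihydrofuran-4-ylmethanol (target numbering, racemic, one enantiomer drawn) | COc1cc(C2=C[C@H](CO[Si](C)(C)CBr)[C@H](c3cc(OC)c(OCc4ccccc4)c(OC)c3)O2)cc(OC)c1OCc1ccccc1
A7 | alternative 3 | all-cis 2,5-bis(4-benzyloxy-3,5-dimethoxyphenyl)tetrahydrofuran with C3 and C4 bridged by CH2–Si(CH3)2–O–CH2 (racemic, one enantiomer drawn) | COc1cc([C@H]2O[C@@H](c3cc(OC)c(OCc4ccccc4)c(OC)c3)[C@@H](CO[Si](C)(C)C5)[C@H]25)cc(OC)c1OCc1ccccc1
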